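**Plan**

- Target: (2S)-5-hydroxy-6,7,3',4'-tetramethoxyflavanone. The SMILES encodes S at C2, the only stereocentre.
- Cuts: O5–H goes back to O5–Me, and the saturated C2–C3 unit goes back to the C2=C3 alkene of the flat flavone. Ring C is then opened at C4a–C4, C4–C3 and O1–C2.
- Enabling feature: C4 is a lone carbonyl carbon bridging C4a of ring A and C3, with O1 on the neighbouring C8a. An ortho-iodophenol (ring A plus O1), CO (C4) and an arylacetylene (C3, C2, ring B) therefore make up the whole skeleton.
- Forward order: rings A and B are bought, iodination marks C4a, and one Pd-catalysed carbonylative annulation closes ring C, the only ring that has to be built.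
- Stereochemistry: catalyst-controlled hydrogenation of C2=C3 with a chiral Ru–NHC complex sets 2S. The C4 carbinol formed alongside is reoxidised, and the chelated 5-OMe is cleaved last under cold, base-free conditions that leave C2 alone.

Key step: step 2

Assumption: SINpEt·HBF4 is 1,3-bis[1-(naphthalen-1-yl)ethyl]-4,5-dihydroimidazolium tetrafluoroborate. Its (R,R) antipode is written for the 2S series. If a trial run shows the opposite sense of induction, the equally accessible (S,S) antipode is used instead.

**Step 1**
Reactants: 1 3,4,5-trimethoxyphenol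
Product: 2 2-iodo-3,4,5-trimethoxyphenol
Conditions: NIS (1.0 equiv), MeCN, −10 to 0 °C, dark
Reagents that add atoms: N-iodosuccinimide, O=C1CCC(=O)N1I
Why: Electrophilic aromatic iodination of a strongly activated phenol, in which the only free ring positions (C2 and C6) are ortho to OH and related by the mirror plane through C1 and C4, so only one mono-iodide can form and one equivalent of NIS in the cold holds back a second iodination.

**Step 2**
Reactants: 2 2-iodo-3,4,5-trimethoxyphenol; 3 4-ethynyl-1,2-dimethoxybenzene; 4 carbon monoxide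
Product: 7 2-(3,4-dimethoxyphenyl)-5,6,7-trimethoxy-4H-chromen-4-one (achiral pentamethoxyflavone), via ortho-hydroxyaryl ynone 5 (not isolated), via beta-diethylaminoenone 6 (not isolated)
Conditions: PdCl2(dppf) (3 mol %), CO (20 bar), Et2NH (solvent and base), 100–120 °C, autoclave
Reagents that add atoms: carbon monoxide (reactant 4), [C-]#[O+]; diethylamine, CCNCC (its atoms stay only in intermediate 6 and leave again on ring closure)
Why: PdCl2(dppf) is reduced in the amine to zerovalent palladium, which inserts into the carbon–iodine bond of 2; migratory insertion of CO gives the aroylpalladium iodide, and amine-assisted transfer of the deprotonated alkyne 3 followed by reductive elimination joins C4a–C4 and C4–C3 in ynone 5 (copper-free carbonylative Sonogashira coupling). Diethylamine adds to C2 of 5 (aza-Michael) to give the push–pull enaminone 6, and the ortho phenol oxygen attacks that same carbon and expels the amine (addition–elimination), forming O1–C2. Ring C, the only ring closed, therefore arises in a 6-endo mode (6-endo-trig on 6, formally 6-endo-dig on 5), and formation of the conjugated 4-pyranone makes the closure irreversible. The closest known reaction is the Pd-catalysed carbonylative annulation of ortho-iodophenols with terminal arylacetylenes in a secondary amine, which gives flavones directly. No stereocentre is created, since 7 is planar. Three selectivities are needed: CO uptake before alkynyl transfer, secured by CO pressure, the absence of copper and the fast aryl migration of the electron-rich ring A; 6-endo rather than 5-exo (aurone) closure, secured because the amine makes C2 the one electrophilic carbon that carries a leaving group; and the ring A pattern, secured because the iodine of 2 sits between OH (future O1) and OMe (future 5-OMe).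

**Step 3**
Reactants: 7 2-(3,4-dimethoxyphenyl)-5,6,7-trimethoxy-4H-chromen-4-one
Product: 8 (2S,4S)-2-(3,4-dimethoxyphenyl)-5,6,7-trimethoxychroman-4-ol (2,4-cis carbinol)
Conditions: [Ru(cod)(2-methylallyl)2] (5 mol %), (R,R)-SINpEt·HBF4 (10 mol %), KOtBu (12 mol %), hexane, 70 °C; then 7, H2 (120 bar), toluene, 25–40 °C
Reagents that add atoms: none
Why: Homogeneous asymmetric hydrogenation of flavones with this chiral Ru–NHC catalyst is established for the substrate class, the C2-symmetric carbene ligands steering hydrogen onto the Re face of C2 to set 2S under catalyst control, while the ketone is reduced as well to the mainly 2,4-cis carbinol whose C4 configuration does not matter, and any ketone 9 left unreduced is simply carried along because step 4 converges on it.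

**Step 4**
Reactants: 8 (2S,4S)-2-(3,4-dimethoxyphenyl)-5,6,7-trimethoxychroman-4-ol
Product: 9 (2S)-2-(3,4-dimethoxyphenyl)-5,6,7-trimethoxychroman-4-one
Conditions: IBX (1.5 equiv), DMSO, rt
Reagents that add atoms: none
Why: Hypervalent-iodine (IBX) oxidation of a secondary benzylic alcohol to the aryl ketone runs without base or strong acid, so it erases the C4 centre without ionising the acid-labile, electron-rich carbinol and without triggering the enolisation or retro-oxa-Michael opening that would touch C2.

**Step 5**
Reactants: 9 (2S)-2-(3,4-dimethoxyphenyl)-5,6,7-trimethoxychroman-4-one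
Product: 11 (2S)-2-(3,4-dimethoxyphenyl)-5-hydroxy-6,7-dimethoxychroman-4-one (target), via dichloroboron chelate 10 (not isolated)
Conditions: BCl3 (1.2 equiv, 1 M in CH2Cl2), CH2Cl2, −78 to −10 °C; then ice-cold 1 M aq HCl
Reagents that add atoms: boron trichloride, ClB(Cl)Cl (its atoms stay only in intermediate 10; only hydrogen is added to 11)
Why: Chelation-directed aryl methyl ether cleavage, in which BCl3 binds C4=O and only the peri 5-OMe can close the six-membered O–B–O chelate 10 with loss of MeCl, so the other four methyl ethers stay, and the cold, base-free medium avoids the enolate and chalcone pathway by which flavanones racemise, so C2 stays S.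

**Compound list**

1 | 3,4,5-trimethoxyphenol | COc1cc(O)cc(OC)c1OC | starting material
2 | 2-iodo-3,4,5-trimethoxyphenol | COc1cc(O)c(I)c(OC)c1OC | intermediate
3 | 4-ethynyl-1,2-dimethoxybenzene | COc1ccc(C#C)cc1OC | starting material
4 | carbon monoxide | [C-]#[O+] | starting material
5 | 3-(3,4-dimethoxyphenyl)-1-(6-hydroxy-2,3,4-trimethoxyphenyl)prop-2-yn-1-one | COc1ccc(C#CC(=O)c2c(O)cc(OC)c(OC)c2OC)cc1OC | intermediate
6 | (E)-3-(diethylamino)-3-(3,4-dimethoxyphenyl)-1-(6-hydroxy-2,3,4-trimethoxyphenyl)prop-2-en-1-one (push–pull alkene of labile geometry, drawn E) | CCN(CC)/C(=C/C(=O)c1c(O)cc(OC)c(OC)c1OC)c1ccc(OC)c(OC)c1 | intermediate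
7 | 2-(3,4-dimethoxyphenyl)-5,6,7-trimethoxy-4H-chromen-4-one | COc1ccc(-c2cc(=O)c3c(OC)c(OC)c(OC)cc3o2)cc1OC | intermediate
8 | (2S,4S)-2-(3,4-dimethoxyphenyl)-5,6,7-trimethoxychroman-4-ol | COc1ccc([C@@H]2C[C@H](O)c3c(cc(OC)c(OC)c3OC)O2)cc1OC | intermediate
9 | (2S)-2-(3,4-dimethoxyphenyl)-5,6,7-trimethoxychroman-4-one | COc1ccc([C@@H]2CC(=O)c3c(cc(OC)c(OC)c3OC)O2)cc1OC | intermediate
10 | (2S)-5-(dichloroboryloxy)-2-(3,4-dimethoxyphenyl)-6,7-dimethoxychroman-4-one, boron also bound to C4=O (dative bond not drawn) | COc1ccc([C@@H]2CC(=O)c3c(cc(OC)c(OC)c3OB(Cl)Cl)O2)cc1OC | intermediate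
11 | (2S)-2-(3,4-dimethoxyphenyl)-5-hydroxy-6,7-dimethoxychroman-4-one | COc1ccc([C@@H]2CC(=O)c3c(cc(OC)c(OC)c3O)O2)cc1OC | target

**Step count**

Total step count: 5.
Longest linear sequence: 5 steps (1 → 2 → 7 → 8 → 9 → 11). Compounds 3 and 4 enter in step 2.

**Steps most likely to fail**

**Risk in step 2.** Oxidative addition and CO insertion must occur at a carbon flanked by OH and OMe on a very electron-rich ring. Three processes may outrun the wanted sequence:
- reductive loss of iodine;
- alkynylation without CO uptake, followed by furan closure;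
- interception of the aroylpalladium species by the amine solvent.

The fallback builds the same ynone by polar chemistry, without palladium or CO gas. It sets out from 1. Magnesium-mediated ortho-formylation (MgCl2, Et3N, paraformaldehyde, MeCN, reflux; Casnati–Skattebøl formylation) should give 6-hydroxy-2,3,4-trimethoxybenzaldehyde F1. The lithium acetylide of 3 is then added (n-BuLi, THF, −78 °C), a little over two equivalents so that the phenol is covered. This gives the racemic propargylic alcohol 2-[3-(3,4-dimethoxyphenyl)-1-hydroxyprop-2-yn-1-yl]-3,4,5-trimethoxyphenol F2. MnO2 in CH2Cl2 oxidises F2 to ynone 5, now isolated, where the route is rejoined. Warming 5 in Et2NH–EtOH closes ring C through 6 to 7, as in the second half of step 2.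

**Risk in step 3.** Facial selectivity may be poor or turnover may stall. The substrate is more heavily oxygenated, more hindered next to C4 and less soluble than the flavones on which the catalyst is established.

The fallback replaces enantioface selection by kinetic resolution. It sets out from 7. Unselective heterogeneous hydrogenation (H2, Pd/C, EtOAc–EtOH) gives racemic 2,4-cis-2-(3,4-dimethoxyphenyl)-5,6,7-trimethoxychroman-4-ol F3. IBX oxidation as in step 4 then gives racemic 2-(3,4-dimethoxyphenyl)-5,6,7-trimethoxychroman-4-one F4. Asymmetric transfer hydrogenation follows (Cp*RhCl[(R,R)-TsDPEN], HCO2H–Et3N, EtOAc, rt). It should consume the matched 2R ketone as (2R,4R)-2-(3,4-dimethoxyphenyl)-5,6,7-trimethoxychroman-4-ol F5. The slow-reacting 2S ketone is recovered by chromatography as 9, where the route is rejoined.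

**Risk in step 5.** Two things may go wrong here:
- Configuration at C2 may erode through Lewis-acid-assisted opening of the O1–C2 bond, helped by the 4'-methoxy donor of ring B, and reclosure.
- The neighbouring 6-OMe may also be cleaved once boron is anchored on O5.

The fallback moves the ether cleavage ahead of the stereocentre and ends with a neutral deprotection. It sets out from 7. BCl3 (CH2Cl2, −78 to 0 °C) gives 5-(dichloroboryloxy)-2-(3,4-dimethoxyphenyl)-6,7-dimethoxy-4H-chromen-4-one F6. Hydrolysis on work-up gives 2-(3,4-dimethoxyphenyl)-5-hydroxy-6,7-dimethoxy-4H-chromen-4-one F7. Benzylation (BnBr, K2CO3, DMF, 60 °C) gives 5-(benzyloxy)-2-(3,4-dimethoxyphenyl)-6,7-dimethoxy-4H-chromen-4-one F8. Hydrogenation as in step 3 gives (2S,4S)-5-(benzyloxy)-2-(3,4-dimethoxyphenyl)-6,7-dimethoxychroman-4-ol F9. IBX as in step 4 gives (2S)-5-(benzyloxy)-2-(3,4-dimethoxyphenyl)-6,7-dimethoxychroman-4-one F10. Hydrogenolysis (H2 1 bar, Pd/C, EtOAc, rt) then frees O5 and arrives at 11.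

**Further compounds**

F1 | step 2 | 6-hydroxy-2,3,4-trimethoxybenzaldehyde | COc1cc(O)c(C=O)c(OC)c1OC
F2 | step 2 | 2-[3-(3,4-dimethoxyphenyl)-1-hydroxyprop-2-yn-1-yl]-3,4,5-trimethoxyphenol (racemic) | COc1ccc(C#CC(O)c2c(O)cc(OC)c(OC)c2OC)cc1OC
F3 | step 3 | racemic 2,4-cis-2-(3,4-dimethoxyphenyl)-5,6,7-trimethoxychroman-4-ol | COc1ccc(C2CC(O)c3c(cc(OC)c(OC)c3OC)O2)cc1OC
F4 | step 3 | racemic 2-(3,4-dimethoxyphenyl)-5,6,7-trimethoxychroman-4-one | COc1ccc(C2CC(=O)c3c(cc(OC)c(OC)c3OC)O2)cc1OC
F5 | step 3 | (2R,4R)-2-(3,4-dimethoxyphenyl)-5,6,7-trimethoxychroman-4-ol | COc1ccc([C@H]2C[C@@H](O)c3c(cc(OC)c(OC)c3OC)O2)cc1OC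
F6 | step 5 | 5-(dichloroboryloxy)-2-(3,4-dimethoxyphenyl)-6,7-dimethoxy-4H-chromen-4-one | COc1ccc(-c2cc(=O)c3c(OB(Cl)Cl)c(OC)c(OC)cc3o2)cc1OC
F7 | step 5 | 2-(3,4-dimethoxyphenyl)-5-hydroxy-6,7-dimethoxy-4H-chromen-4-one | COc1ccc(-c2cc(=O)c3c(O)c(OC)c(OC)cc3o2)cc1OC
F8 | step 5 | 5-(benzyloxy)-2-(3,4-dimethoxyphenyl)-6,7-dimethoxy-4H-chromen-4-one | COc1ccc(-c2cc(=O)c3c(OCc4ccccc4)c(OC)c(OC)cc3o2)cc1OC
F9 | step 5 | (2S,4S)-5-(benzyloxy)-2-(3,4-dimethoxyphenyl)-6,7-dimethoxychroman-4-ol | COc1ccc([C@@H]2C[C@H](O)c3c(cc(OC)c(OC)c3OCc4ccccc4)O2)cc1OC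
F10 | step 5 | (2S)-5-(benzyloxy)-2-(3,4-dimethoxyphenyl)-6,7-dimethoxychroman-4-one | COc1ccc([C@@H]2CC(=O)c3c(cc(OC)c(OC)c3OCc4ccccc4)O2)cc1OC
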